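# Proposed synthesis of CNP0244624.1 (20) through an intramolecular furan–oxyallyl [4+3] cycloaddition

## The problem

The target 20 is a cis-fused bicyclo[5.3.0]decane, configured 1R,3R,6R,7S,10R in the locants used throughout. Ring A is five-membered (C3–C7) and ring B seven-membered (C1, C2, C3, C7–C10); C1 is the ester carbon, C3 the angular C–CH3, C6 the CH–isopropyl, C7 the ring-fusion carbinol and C10 the methyl carbinol, and α denotes the face of the C3 methyl group. Ring A carries three contiguous stereocentres, two of them fully substituted, with C3–CH3, C6–isopropyl and C7–OH all α. Ring B carries a trans-1,2-diol unit in which the tertiary C10–OH is β and the acylated secondary C1–O is α. Only C6 is a plain CH stereocentre that asymmetric catalysis can set on an open chain, so it has to control C7 and C3, and the C7 hydroxyl is then the only handle from which C1 and C10 can be set. C7 and C10 are 1,4-related across ring B, so the two tertiary hydroxyls can ionise, eliminate or close a transannular ether under acid, and the anisate has to be placed late on a hindered secondary alcohol. The enabling feature is that C7–C8–C9–C10, oxygenated at both ends and methylated at C10, is a 2,5-disubstituted furan in disguise, while C3–C2–C1 can react as an oxyallyl cation tethered to it by C4–C5–C6. The cost is that the oxyallyl leaves its oxygen on C2, where the target has none, and the furan oxygen bridges C7 and C10 on one face, whereas the target has C10–OH opposite to C7–OH; both must be corrected after the cycloaddition.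

## Retrosynthesis

**Ester C–O bond (20 ⇒ 18 + 19).** The anisate is the most labile function and sits on the only secondary oxygen. Cutting it first leaves triol 18, whose two other hydroxyls are tertiary, so no protecting group is needed. The forward step is a selective acylation with 4-methoxybenzoyl chloride 19.

**C10–OH and C1–O bonds (18 ⇒ 17 ⇒ 16).** The trans-diol is traced to the α-epoxide 17 and from there to alkene 16.
- A cis-dihydroxylation of 16 would give the wrong relative configuration.
- Keeping and shifting the C2 oxygen instead would end in an SN2 inversion at a neopentyl-type C1 next to a tertiary alcohol.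
- An epoxide opened by water at its tertiary carbon gives the trans arrangement by mechanism, and the C7 hydroxyl, 1,4 across ring B, can deliver the oxygen to the α face.
- In 17 the C7 hydroxyl lies on the same face as the epoxide oxygen and cannot open it from the back.

Two stereocentres disappear. The forward steps must give α-delivery and inversion at C10.

**C2 carbonyl added back (16 ⇒ 15 ⇒ 14 ⇒ 13).** The C1=C10 alkene of 16 is traced through silyl ether 15 and dithiolane 14 to enone 13, whose C2 carbonyl marks the former oxyallyl carbon. Thioketal desulfurisation is chosen because hydrazone-based reductions of an enone move the double bond. The C7 oxygen is silylated so that it cannot re-add to the enone. The forward demand is C=O to CH2 with the alkene left in place.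

**C10–O bond of the bridge (13 ⇒ 12 ⇒ 11).** Enone 13 is the retro-oxa-Michael product of the oxygen-bridged ketone 12. Because C3 is quaternary, enolisation can only go toward C1, so the bridge can only open at C10. This one operation frees the C7 oxygen and erases the C10 configuration that the bridge imposes. 12 comes from 11 by saturating the strained C8=C9 alkene before the opening, which avoids a dienone.

**C3–C7 and C1–C10 bonds (11 ⇒ 9 via 10).** This is the key cut. Single-bond closures of ring A or of ring B (see below) each remove one ring. This cut removes both rings and three stereocentres and leads to the open-chain chloro ketone 9 with one stereocentre. The forward reaction must choose the furan face and the compact mode of approach.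

**C3–Cl bond (9 ⇒ 8 ⇒ 7).** Chlorinating after simple saturation of 7 would leave the regiochemistry (C1 versus C3) open and would need reagents that attack the furan. Conjugate hydrosilylation of enone 7 instead fixes the enol double bond at C2=C3 in 8, and a mild N-chloro reagent then places chlorine at C3.

**C3=C4 bond (7 ⇒ 6 + 3; 3 ⇒ 1).** A Wittig reaction joins aldehyde 6 to the four-carbon ylide 3, made from 3-bromobutan-2-one 1. The required (E)-geometry is irrelevant after step 4, so the step only has to be efficient.

**C6–furan bond (6 ⇒ 4 + 5).** An iminium-catalysed Friedel–Crafts addition of 2-methylfuran 4 to (E)-4-methylpent-2-enal 5 sets C6, the only stereocentre that is made by a catalyst. All others are relayed from it.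

## Roads not taken

**Alternative 1:** The cut is the C6–C7 bond of ring A. A 2,2-disubstituted cyclohept-4-enone A2, holding ring B, the C1=C10 alkene and the quaternary C3 with a 2-methylallylsilane-terminated chain, would be closed with TiCl4 by Hosomi–Sakurai addition of the allylsilane γ-carbon C6 to the C7 ketone, giving hydroazulenol A1.
- Merits: the C7 carbinol must form cis to the C3 methyl because the tether can only reach the carbonyl face on its own side. The ring B alkene is already where the endgame needs it. After saturation of the isopropenyl group, A1 would meet the present route at 16 without any carbonyl removal, so it is shorter after its key step.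
- Weak points: A2 needs an enantioselective synthesis of an α-quaternary cycloheptenone. The C6 configuration (isopropyl cis to OH) depends on allylsilane geometry and on the synclinal or antiperiplanar approach. The tertiary homoallylic alcohol A1 is exposed to TiCl4. The ring alkene and the isopropenyl group must later be told apart in a hydrogenation.
- Comparison: the chosen plan needs four more steps to reach 16. Against that, its absolute configuration comes from one catalytic step on a simple enal, and C3 is created relative to C6 in the same event that closes both rings.

**Alternative 2:** The cut is the C9–C10 bond, made by migration. Anodic oxidation of the cis-hydrindane β-hydroxy acid A4 (carbon anode, methanol, partly neutralised) would expel CO2, generate a cation at C10 and let C9 shift from C1 to C10, expanding the six-membered ring to the hydroazulenone A3.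
- Merits: the oxygen ends up on C1, where the target has it, so no 1,2-transposition or deoxygenation is needed, which is better than the chosen plan. Six-membered precursors are easier to build with stereocontrol.
- Weak points: A4 already contains C3, C6 and C7 and needs its own multistep synthesis. The cation at C10 is secondary and can be trapped by methanol, eliminate or fragment instead of triggering the shift. The C10 hydroxyl must still be introduced at the more substituted α-carbon of A3 with β-configuration, and the C1 ketone reduced to the α-alcohol, both without a built-in controlling element.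
- Comparison: the chosen plan pays for the misplaced C2 oxygen with three steps. In return it derives C1 and C10 together from one epoxide, by a directed delivery and a stereospecific opening.

**Alternative 3:** The cut is the C3–C7 bond alone. SmI2 (divalent samarium) with HMPA would reduce the C7 ketone of the acyclic keto enoate A6 to a ketyl that adds 5-exo to C3 of the (E)-enoate, giving cyclopentanol A5.
- Merits: A6 is easy to assemble. The usual anti relationship between the ketyl oxygen and the ester-bearing arm would place the C7 hydroxyl cis to the C3 methyl, as required. After the ester is turned into a vinyl group, ring-closing metathesis with the second-generation Grubbs catalyst could form C1=C10 and meet the present route at 16, again without carbonyl removal, so the step count is comparable or lower.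
- Weak points: a β,β-disubstituted enoate is a slow ketyl acceptor, so simple ketone reduction and pinacol coupling compete. Control of C7 by the adjacent C6 isopropyl group is not assured. Ring B needs a second ring-forming step, and the C10 methyl and the alkene have to be carried in a separate chain.
- Comparison: the chosen plan closes both rings in one step and brings C7–C10 with the C10 methyl in a commercial furan. Alternative 3 has the milder key step and no oxygen to remove.

Key step: step 6

Assumption: the (2R,5R) antipode of the imidazolidinone is assigned by analogy with the established sense of arene addition to (E)-enals in this catalyst family (the (2S,5S) series gives R adducts of but-2-enal, which corresponds to S here because isopropyl outranks the CH2CHO arm). If the sense is opposite for this pair, the (2S,5S) catalyst is used.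

Remark: 9 is used as the mixture of C3 epimers, since C3 becomes trigonal in 10.

## Route

Step 1
Reactants: 1 3-bromobutan-2-one
Product: 3 3-(triphenyl-λ5-phosphanylidene)butan-2-one, via (3-oxobutan-2-yl)triphenylphosphonium bromide 2 (not isolated)
Conditions: PPh3, toluene, 80 °C; then 2 M aq NaOH, CH2Cl2, rt
Reagents that add atoms: triphenylphosphine, c1ccc(cc1)P(c1ccccc1)c1ccccc1
Why: SN2 quaternisation of the phosphine by the α-bromo ketone and deprotonation of the acidic α-CH give the acyl-stabilised ylide; this is a standard Wittig reagent preparation.

Step 2
Reactants: 4 2-methylfuran; 5 (E)-4-methylpent-2-enal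
Product: 6 (R)-4-methyl-3-(5-methylfuran-2-yl)pentanal
Conditions: (2R,5R)-5-benzyl-2-tert-butyl-3-methylimidazolidin-4-one·CF3CO2H (20 mol %), CH2Cl2/i-PrOH, −40 °C
Reagents that add atoms: none
Why: Iminium-catalysed asymmetric Friedel–Crafts alkylation with the second-generation imidazolidinone: the free C5 position of the furan adds to the β-carbon of the chiral iminium ion on the face not covered by the benzyl group, which sets C6 as R.

Step 3
Reactants: 6 (R)-4-methyl-3-(5-methylfuran-2-yl)pentanal; 3 3-(triphenyl-λ5-phosphanylidene)butan-2-one
Product: 7 (6R,3E)-3,7-dimethyl-6-(5-methylfuran-2-yl)oct-3-en-2-one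
Conditions: toluene, 100 °C
Reagents that add atoms: none
Why: Wittig olefination with a stabilised α-branched acyl ylide should give the (E)-trisubstituted enone; C6 is β to the aldehyde, cannot enolise and is untouched.

Step 4
Reactants: 7 (6R,3E)-3,7-dimethyl-6-(5-methylfuran-2-yl)oct-3-en-2-one
Product: 8 triethyl{[(6R)-3,7-dimethyl-6-(5-methylfuran-2-yl)oct-2-en-2-yl]oxy}silane (E/Z mixture)
Conditions: Et3SiH, RhCl(PPh3)3 (1 mol %), THF, 50 °C
Reagents that add atoms: triethylsilane, CC[SiH](CC)CC
Why: Rhodium-catalysed 1,4-hydrosilylation of an enone with a monohydrosilane gives the enol silane with the double bond fixed at C2=C3, which carries the regiochemical information for chlorination at C3; the furan is inert to these conditions.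

Step 5
Reactants: 8 triethyl{[(6R)-3,7-dimethyl-6-(5-methylfuran-2-yl)oct-2-en-2-yl]oxy}silane
Product: 9 (6R)-3-chloro-3,7-dimethyl-6-(5-methylfuran-2-yl)octan-2-one (both C3 epimers)
Conditions: NCS, NaHCO3, THF, −20 → 0 °C
Reagents that add atoms: N-chlorosuccinimide, O=C1CCC(=O)N1Cl
Why: Electrophilic α-chlorination of a silyl enol ether places chlorine on the fully substituted enol carbon C3; the tetrasubstituted enol silane is far more nucleophilic than the dialkylfuran, so a mild N-chloro imide at low temperature should spare the ring.

Step 6
Reactants: 9 (6R)-3-chloro-3,7-dimethyl-6-(5-methylfuran-2-yl)octan-2-one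
Product: 11 5,8-dimethyl-2-(propan-2-yl)-11-oxatricyclo[6.2.1.0^{1,5}]undec-9-en-6-one (7,10-oxygen-bridged hydroazulen-2-one with C8=C9; C3–CH3, C6–isopropyl and the bridge all α), via oxyallyl cation 10 (not isolated)
Conditions: Et3N, CF3CH2OH, rt
Reagents that add atoms: none
Why: Triethylamine enolises 9 toward C1 (C3 carries no hydrogen) and the enolate loses chloride in the ionising, weakly nucleophilic alcohol to give oxyallyl cation 10, a two-electron three-carbon partner that adds across the α-carbons of the furan and forms C3–C7 and C1–C10. The closest known reaction type is the base-mediated intramolecular oxyallyl–furan [4+3] cycloaddition of α-halo ketones that carry the furan on a three-atom tether. Ring A closes through the tether as C3–C7 forms (five-membered ring from the cation terminus onto the tethered furan carbon), and ring B closes as the seven-membered carbocycle of the cycloaddition itself (C1–C2–C3 joined to C7–C10) under the C7–O–C10 bridge. C7, and with it C10, which the bridge ties to the same face, is set by C6: the tether must leave the furan plane toward the cation, and of the two other substituents on C6 the hydrogen takes the place next to C8–H (allylic 1,3-strain), so the isopropyl group lies on the side of the furan oxygen and fixes the face that is attacked. C3 is set by the mode of approach: only the cation with the tether on the terminus position syn to the oxyallyl oxygen can reach C7 without strain, and the compact (boat-like) approach that furans prefer with weakly electrophilic oxyallyls then puts C4 equatorial and the methyl group axial on the new pyranone ring, which means methyl syn to the bridge and a cis 5/7 fusion. The step therefore needs facial selectivity at the furan, secured by the stereocentre directly on the furan carbon, and a preference for the compact over the extended approach, favoured by the short tether and the mild, Lewis-acid-free generation of the cation; the extended approach would give the C3 epimer. Both C3 epimers of 9 converge on the same cation.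

Step 7
Reactants: 11 5,8-dimethyl-2-(propan-2-yl)-11-oxatricyclo[6.2.1.0^{1,5}]undec-9-en-6-one
Product: 12 5,8-dimethyl-2-(propan-2-yl)-11-oxatricyclo[6.2.1.0^{1,5}]undecan-6-one (8,9-dihydro derivative of 11)
Conditions: H2 (1 atm), 10% Pd/C, EtOAc, rt
Reagents that add atoms: none
Why: Catalytic hydrogenation of the strained disubstituted alkene of the oxabicycle creates no stereocentre and leaves the ketone and the bridge intact; it is done now so that the bridge opening cannot give a dienone.

Step 8
Reactants: 12 5,8-dimethyl-2-(propan-2-yl)-11-oxatricyclo[6.2.1.0^{1,5}]undecan-6-one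
Product: 13 cis-fused 3,10-dimethyl-6-(propan-2-yl)-7-(triethylsilyloxy)bicyclo[5.3.0]dec-1(10)-en-2-one (route locants; C3–CH3, C6–isopropyl and C7–OSiEt3 α)
Conditions: TESOTf, Et3N, CH2Cl2, 0 °C → rt
Reagents that add atoms: triethylsilyl trifluoromethanesulfonate, CC[Si](CC)(CC)OS(=O)(=O)C(F)(F)F
Why: Soft enolisation toward C1 (the only enolisable side) with silyl activation of the bridge oxygen triggers an E1cB-type β-elimination (retro-oxa-Michael): C10–O breaks, C1=C10 forms, and the released C7 oxygen is trapped as its silyl ether, which blocks re-addition. C10 becomes trigonal, so the configuration imposed by the bridge is erased, while C3, C6 and C7 are untouched.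

Step 9
Reactants: 13 cis-fused 3,10-dimethyl-6-(propan-2-yl)-7-(triethylsilyloxy)bicyclo[5.3.0]dec-1(10)-en-2-one
Product: 14 spiro-1,3-dithiolane of 13 at C2 (2,2-ethylenedithio ketal; alkene still C1=C10)
Conditions: HS(CH2)2SH, BF3·OEt2 (0.5 equiv), CH2Cl2, −20 → 0 °C
Reagents that add atoms: ethane-1,2-dithiol, SCCS
Why: Lewis-acid-catalysed dithioketalisation of a conjugated ketone proceeds without migration of the double bond, in contrast to O-ketals; the C7 silyl ether prevents acid-catalysed re-closure of the oxygen bridge.

Step 10
Reactants: 14 spiro-1,3-dithiolane of 13 at C2
Product: 15 cis-fused triethyl{[3,10-dimethyl-6-(propan-2-yl)bicyclo[5.3.0]dec-1(10)-en-7-yl]oxy}silane (route locants; silyl ether of 16)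
Conditions: Raney Ni (W-2, deactivated in acetone), EtOH, rt → 60 °C
Reagents that add atoms: none
Why: Hydrogenolytic desulfurisation reduces C2 to CH2 and, with deactivated nickel, leaves the trisubstituted C1=C10 alkene in place (the classical enone-to-alkene sequence); no stereocentre is touched.

Step 11
Reactants: 15 cis-fused triethyl{[3,10-dimethyl-6-(propan-2-yl)bicyclo[5.3.0]dec-1(10)-en-7-yl]oxy}silane
Product: 16 cis-fused 3,10-dimethyl-6-(propan-2-yl)bicyclo[5.3.0]dec-1(10)-en-7-ol (route locants; C3–CH3, C6–isopropyl and C7–OH α)
Conditions: TBAF, THF, 50 °C
Reagents that add atoms: none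
Why: Fluoride cleavage of the hindered tertiary silyl ether frees the C7 hydroxyl, which is needed as the directing group of the next step; the conditions are neutral to the alkene.

Step 12
Reactants: 16 cis-fused 3,10-dimethyl-6-(propan-2-yl)bicyclo[5.3.0]dec-1(10)-en-7-ol
Product: 17 1α,10α-epoxide of 16 (epoxide oxygen on the face of the C7 hydroxyl; C10–CH3 β)
Conditions: VO(acac)2 (5 mol %), t-BuOOH, CH2Cl2, 0 °C → rt
Reagents that add atoms: tert-butyl hydroperoxide, CC(C)(C)OO
Why: Hydroxyl-directed epoxidation: the vanadium alkoxide of the C7 hydroxyl, which sits across ring B from the alkene (bishomoallylic on both sides), delivers the peroxide oxygen to the α face, which sets C1 with oxygen α.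

Step 13
Reactants: 17 1α,10α-epoxide of 16
Product: 18 cis-fused 3α,10α-dimethyl-6α-(propan-2-yl)bicyclo[5.3.0]decane-1α,7α,10β-triol (route locants)
Conditions: HClO4 (cat.), THF/H2O, 0 °C
Reagents that add atoms: water, O
Why: Acid-catalysed epoxide hydrolysis: water attacks the tertiary C10 from the β face with inversion, giving C10–OH β and C10–CH3 α while the epoxide oxygen stays on C1 as the α-hydroxyl, which is the trans-diol of the target. The C7 hydroxyl lies on the same face as the leaving oxygen and cannot displace it from the back.

Step 14
Reactants: 18 cis-fused 3α,10α-dimethyl-6α-(propan-2-yl)bicyclo[5.3.0]decane-1α,7α,10β-triol; 19 4-methoxybenzoyl chloride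
Product: 20 CNP0244624.1, the C1 4-methoxybenzoate of 18 (1R,3R,6R,7S,10R in route locants)
Conditions: pyridine, DMAP (cat.), CH2Cl2, 0 °C → rt
Reagents that add atoms: none
Why: DMAP-catalysed acylation takes place only at the secondary C1 hydroxyl; the two tertiary hydroxyls do not react under these conditions and no stereocentre is affected.

## Compound list

1 | 3-bromobutan-2-one | CC(Br)C(C)=O | starting material
2 | (3-oxobutan-2-yl)triphenylphosphonium bromide | CC(=O)C(C)[P+](c1ccccc1)(c1ccccc1)c1ccccc1.[Br-] | intermediate (not isolated)
3 | 3-(triphenyl-λ5-phosphanylidene)butan-2-one | CC(=O)C(C)=P(c1ccccc1)(c1ccccc1)c1ccccc1 | intermediate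
4 | 2-methylfuran | Cc1ccco1 | starting material
5 | (E)-4-methylpent-2-enal | CC(C)/C=C/C=O | starting material
6 | (R)-4-methyl-3-(5-methylfuran-2-yl)pentanal | O=CC[C@H](C(C)C)c1ccc(C)o1 | intermediate
7 | (6R,3E)-3,7-dimethyl-6-(5-methylfuran-2-yl)oct-3-en-2-one | CC(=O)/C(C)=C/C[C@H](C(C)C)c1ccc(C)o1 | intermediate
8 | triethyl{[(6R)-3,7-dimethyl-6-(5-methylfuran-2-yl)oct-2-en-2-yl]oxy}silane (E/Z mixture) | CC(O[Si](CC)(CC)CC)=C(C)CC[C@H](C(C)C)c1ccc(C)o1 | intermediate
9 | (6R)-3-chloro-3,7-dimethyl-6-(5-methylfuran-2-yl)octan-2-one (both C3 epimers) | CC(=O)C(C)(Cl)CC[C@H](C(C)C)c1ccc(C)o1 | intermediate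
10 | oxyallyl cation (zwitterion) from 9 | C=C([O-])[C+](C)CC[C@H](C(C)C)c1ccc(C)o1 | intermediate (not isolated)
11 | 5,8-dimethyl-2-(propan-2-yl)-11-oxatricyclo[6.2.1.0^{1,5}]undec-9-en-6-one (C3–CH3, C6–isopropyl, bridge oxygen all α) | C1C(=O)[C@@]2(C)CC[C@H](C(C)C)[C@@]2(O3)C=C[C@@]13C | intermediate
12 | 5,8-dimethyl-2-(propan-2-yl)-11-oxatricyclo[6.2.1.0^{1,5}]undecan-6-one | C1C(=O)[C@@]2(C)CC[C@H](C(C)C)[C@@]2(O3)CC[C@@]13C | intermediate
13 | cis-fused 3,10-dimethyl-6-(propan-2-yl)-7-(triethylsilyloxy)bicyclo[5.3.0]dec-1(10)-en-2-one | CC1=CC(=O)[C@@]2(C)CC[C@H](C(C)C)[C@@]2(O[Si](CC)(CC)CC)CC1 | intermediate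
14 | spiro-1,3-dithiolane of 13 at C2 | CC1=CC3(SCCS3)[C@@]2(C)CC[C@H](C(C)C)[C@@]2(O[Si](CC)(CC)CC)CC1 | intermediate
15 | triethylsilyl ether of 16 | CC1=CC[C@@]2(C)CC[C@H](C(C)C)[C@@]2(O[Si](CC)(CC)CC)CC1 | intermediate
16 | cis-fused 3,10-dimethyl-6-(propan-2-yl)bicyclo[5.3.0]dec-1(10)-en-7-ol | CC1=CC[C@@]2(C)CC[C@H](C(C)C)[C@@]2(O)CC1 | intermediate
17 | 1α,10α-epoxide of 16 | O1[C@@H]2C[C@@]3(C)CC[C@H](C(C)C)[C@@]3(O)CC[C@]12C | intermediate
18 | 3α,10α-dimethyl-6α-(propan-2-yl)bicyclo[5.3.0]decane-1α,7α,10β-triol | O[C@@H]1C[C@@]2(C)CC[C@H](C(C)C)[C@@]2(O)CC[C@@]1(C)O | intermediate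
19 | 4-methoxybenzoyl chloride | COc1ccc(cc1)C(Cl)=O | starting material
20 | CNP0244624.1 (C1 4-methoxybenzoate of 18) | COc1ccc(C(=O)O[C@@H]2C[C@@]3(C)CC[C@H](C(C)C)[C@@]3(O)CC[C@@]2(C)O)cc1 | target

## Step count and risks

Total: 14 steps. Longest linear sequence: 13 steps (steps 2–14, from 4 and 5); step 1 is a one-step side branch that joins at step 3.

**Step 6 (key step).** The most likely failure is poor discrimination between the compact and the extended approach, which would erode the C3 configuration. Loss of facial selectivity is also possible if the isopropyl/hydrogen preference at C6 is small. The cation may also be diverted by solvent capture or Favorskii-type collapse, because it is disubstituted at one terminus and the alcohol is a weak nucleophile. Fallback: from 9, soft enolisation (TESOTf, Et3N, CH2Cl2) gives the 2-(triethylsilyloxy)allylic chloride F1. Chloride abstraction with AgClO4 in nitromethane at low temperature generates the 2-silyloxyallyl cation under aprotic, non-nucleophilic conditions. Cycloaddition and desilylation on work-up return to the route at 11.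

**Step 9 (with step 10).** Thioketalisation may be slow at a carbonyl flanked by the quaternary C3. The thiol may add in the conjugate sense, or the Lewis acid may remove the silyl group and allow the bridge to re-close. In step 10 the alkene may be partly saturated or shifted on nickel. Fallback, which bypasses both steps: from 13, Luche reduction (NaBH4, CeCl3·7H2O, MeOH) gives the allylic alcohol F2, and acetylation (Ac2O, pyridine, DMAP) gives the allylic acetate F3. Allylic hydride substitution with LiBHEt3 and Pd(PPh3)4 (zerovalent palladium), in which hydride goes to the less substituted allyl terminus C2, returns to the route at 15.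

**Step 12.** The remote tertiary hydroxyl may bind vanadium poorly, which would give weak facial direction. Any oxygen delivered to the β face would then be lost by transannular attack of the C7 hydroxyl at C10. Fallback: from 15, where the silyl group rules out that attack, epoxidation with mCPBA/NaHCO3 is made productive for either face. The α-epoxide silyl ether F4 is desilylated (TBAF) and rejoins at 17. The β-epoxide silyl ether F5 is opened at the secondary C1 with inversion by caesium 4-methoxybenzoate and 4-methoxybenzoic acid in DMF at 90 °C to give the C7-silylated ester F6, and TBAF then returns to the route at 20.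

**Step 13.** The opening may take on carbocation character at C10, with loss of stereochemical fidelity, elimination toward allylic alcohols or a hydride shift to a C1 ketone. Fallback: from 17, heating with 4-methoxybenzoic acid without mineral acid opens the epoxide at C10 with inversion to the tertiary ester F7. A base-mediated (DBU) 1,2-acyl shift to the less hindered secondary C1 oxygen then returns to the route at 20, bypassing 18.

## Further compounds

F1 | step 6 | {[(6R)-3-chloro-3,7-dimethyl-6-(5-methylfuran-2-yl)oct-1-en-2-yl]oxy}triethylsilane | C=C(O[Si](CC)(CC)CC)C(C)(Cl)CC[C@H](C(C)C)c1ccc(C)o1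
F2 | step 9 | allylic alcohol from 13 (C2–OH, either epimer) | CC1=CC(O)[C@@]2(C)CC[C@H](C(C)C)[C@@]2(O[Si](CC)(CC)CC)CC1
F3 | step 9 | acetate of F2 | CC1=CC(OC(C)=O)[C@@]2(C)CC[C@H](C(C)C)[C@@]2(O[Si](CC)(CC)CC)CC1
F4 | step 12 | 1α,10α-epoxide of 15 (triethylsilyl ether of 17) | O1[C@@H]2C[C@@]3(C)CC[C@H](C(C)C)[C@@]3(O[Si](CC)(CC)CC)CC[C@]12C
F5 | step 12 | 1β,10β-epoxide of 15 | O1[C@H]2C[C@@]3(C)CC[C@H](C(C)C)[C@@]3(O[Si](CC)(CC)CC)CC[C@@]12C
F6 | step 12 | C7 triethylsilyl ether of 20 | COc1ccc(C(=O)O[C@@H]2C[C@@]3(C)CC[C@H](C(C)C)[C@@]3(O[Si](CC)(CC)CC)CC[C@@]2(C)O)cc1
F7 | step 13 | C10 4-methoxybenzoate of 18 (tertiary ester, C1–OH free) | O[C@@H]1C[C@@]2(C)CC[C@H](C(C)C)[C@@]2(O)CC[C@@]1(C)OC(=O)c1ccc(OC)cc1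
A1 | alternative 1 | cis-fused hydroazulenol with isopropenyl group and C1=C10 alkene | CC1=CC[C@@]2(C)CC[C@H](C(C)=C)[C@@]2(O)CC1
A2 | alternative 1 | 2,5-dimethyl-2-[4-methyl-5-(trimethylsilyl)pent-3-enyl]cyclohept-4-en-1-one | CC1=CC[C@@](C)(CCC=C(C)C[Si](C)(C)C)C(=O)CC1
A3 | alternative 2 | 10-methylhydroazulen-1-one, C7 triethylsilyl ether | O=C1C[C@@]3(C)CC[C@H](C(C)C)[C@@]3(O[Si](CC)(CC)CC)CC[C@@H]1C
A4 | alternative 2 | cis-hydrindane β-hydroxy acid (2-(1-hydroxyhydrindan-1-yl)propanoic acid, C7 triethylsilyl ether) | OC(=O)C(C)C1(O)C[C@@]2(C)CC[C@H](C(C)C)[C@@]2(O[Si](CC)(CC)CC)CC1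
A5 | alternative 3 | cyclopentanol with ester and isopropenyl-terminated side chains | COC(=O)C[C@@]1(C)CC[C@H](C(C)C)[C@@]1(O)CCC(C)=C
A6 | alternative 3 | methyl (2E,6R)-3,10-dimethyl-7-oxo-6-(propan-2-yl)undeca-2,10-dienoate | COC(=O)/C=C(\C)CC[C@H](C(C)C)C(=O)CCC(C)=C
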